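The ten-membered carbocycle C1–C10 is not closed directly. It arises from an eleven-membered thiacycle 1,1-dioxide in which sulfur bridges C1 and C10: a Ramberg–Bäcklund ring contraction expels SO2 and forms the C1–C10 bond as the trisubstituted E-alkene in one operation. The step exploits that C1=C10 is flanked by two plain CH2 groups (C2, C9), so it maps onto a simple dialkyl sulfone without β-leaving groups. The precursor, a cyclic sulfone fused to the C12/O8 γ-lactone and already carrying the ring-cis C4=C5 alkene and the C6–C8 stereotriad, is assembled by a boron aldol/lactonisation, a CBS reduction and a macrocyclic thioether alkylation.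

Key step: step 13

Remarks on the chemistry:
- Atom labels C1–C15 follow germacrane numbering of the target (O8 = lactone oxygen, O6 = free hydroxyl, C15 = acyloxymethyl carbon, C14 = methyl on C10).
- Thioacetate 15 is used as the racemate, so compounds 16–25 are mixtures of C10 epimers; this is without consequence because C10 becomes sp2 in step 13. Compounds 28 and 29 are C11 epimer mixtures.
- The antipode of the boron reagent in step 8 is chosen from the recalled sense of induction of Z-enol diisopinocampheylborinates; the sense is reagent-controlled, so the other antipode would give the enantiomeric series.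
- TBS = tert-butyl(dimethyl)silyl, TIPS = triisopropylsilyl, Ipc = isopinocampheyl.

Step 1
Reactants: 1 4-chlorobutanoyl chloride; 2 2,2-dimethyl-1,3-dioxane-4,6-dione
Product: 4 methyl 6-chloro-3-oxohexanoate, via acyl dione 3 (not isolated)
Conditions: pyridine, CH2Cl2, 0 °C → rt; then MeOH, reflux
Reagents that add atoms: methanol, CO
Why: C-acylation of the acidic dione and methanolysis of the acyl derivative with loss of acetone and CO2 is the standard β-keto ester synthesis.

Step 2
Reactants: 4 methyl 6-chloro-3-oxohexanoate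
Product: 5 methyl (2E)-6-chloro-3-[(trifluoromethylsulfonyl)oxy]hex-2-enoate
Conditions: Tf2O, aq. Me4NOH, hexane, 5 °C
Reagents that add atoms: trifluoromethanesulfonic anhydride, O=S(=O)(OS(=O)(=O)C(F)(F)F)C(F)(F)F
Why: O-sulfonylation of the non-chelated tetramethylammonium enolate, which adopts the extended geometry, should give the E-enol triflate (triflate trans to the ester), a stereoselective enol triflate formation from a β-keto ester.

Step 3
Reactants: 5 enol triflate; 6 (tributylstannyl)methanol
Product: 7 methyl (2E)-6-chloro-3-(hydroxymethyl)hex-2-enoate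
Conditions: Pd(PPh3)4 (5 mol %), LiCl, 1,4-dioxane, 90 °C
Reagents that add atoms: none
Why: Stille coupling transfers the hydroxymethyl group with retention, so C15 ends trans to the ester carbon (later C6) and the chloropropyl chain (C3) cis to it, which is the ring-cis C4=C5 geometry of the target; the trans hydroxy ester cannot lactonise.

Step 4
Reactants: 7 hydroxy ester
Product: 8 methyl (2E)-3-{[tert-butyl(dimethyl)silyl]oxymethyl}-6-chlorohex-2-enoate
Conditions: TBSCl, imidazole, CH2Cl2, rt
Reagents that add atoms: tert-butyl(chloro)dimethylsilane, CC(C)(C)[Si](C)(C)Cl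
Why: Standard silylation of the primary allylic alcohol protects O15 through the organometallic and basic steps.

Step 5
Reactants: 8 silyl ether ester
Product: 9 (2E)-3-{[tert-butyl(dimethyl)silyl]oxymethyl}-6-chlorohex-2-enoic acid
Conditions: LiOH·H2O, THF/MeOH/H2O, 40 °C; then 1 M HCl to pH 4, 0 °C
Reagents that add atoms: lithium hydroxide, [Li+].[OH-]
Why: Saponification of the enoate leaves the silyl ether and the primary chloride intact and does not touch the alkene geometry.

Step 6
Reactants: 9 enoic acid; 10 (3-ethoxy-3-oxopropyl)zinc bromide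
Product: 12 ethyl (5E)-6-{[tert-butyl(dimethyl)silyl]oxymethyl}-9-chloro-4-oxonon-5-enoate, via acid chloride 11 (not isolated)
Conditions: 1-chloro-N,N,2-trimethylprop-1-en-1-amine, CH2Cl2, 0 °C; then 10, Pd(PPh3)4 (5 mol %), THF, 0 °C → rt
Reagents that add atoms: none
Why: Neutral formation of the acid chloride and Negishi acylation (zerovalent palladium) by the zinc homoenolate give the γ-keto ester (C12, C11, C7 attached to C6) without affecting the alkyl chloride or the enone geometry.

Step 7
Reactants: 13 (2E)-but-2-enal; 14 ethanethioic S-acid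
Product: 15 S-(4-oxobutan-2-yl) ethanethioate (racemic)
Conditions: Et3N (5 mol %), CH2Cl2, 0 °C → rt
Reagents that add atoms: none
Why: Thia-Michael addition of the thioacid to the enal places sulfur on the future C10 next to the C14 methyl and leaves C8 as the aldehyde.

Step 8
Reactants: 12 γ-keto ester; 15 thioacetate aldehyde
Product: 17 (4R,5S)-5-[2-(acetylsulfanyl)propyl]-4-[(2E)-3-{[tert-butyl(dimethyl)silyl]oxymethyl}-6-chlorohex-2-enoyl]oxolan-2-one, via aldol hydroxy ester 16 (not isolated)
Conditions: (+)-Ipc2BOTf [from (−)-α-pinene], i-Pr2NEt, CH2Cl2, −78 °C; 15, −78 → −20 °C; 30% H2O2, MeOH, pH 7 buffer, 0 °C; then PPTS (cat.), toluene, 50 °C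
Reagents that add atoms: none
Why: Regioselective α′-enolisation at C7 gives the Z-boron enolate, whose chair-like aldol transition state should deliver the 7,8-syn aldol with reagent-controlled attack on the aldehyde face that gives (8S), and acid then closes the trans-disubstituted γ-lactone from O8 onto C12; any cis-lactone can be equilibrated at C7, which is α to the ketone.

Step 9
Reactants: 17 lactone ketone
Product: 18 (4S,5S)-5-[2-(acetylsulfanyl)propyl]-4-[(1R,2E)-3-{[tert-butyl(dimethyl)silyl]oxymethyl}-6-chloro-1-hydroxyhex-2-en-1-yl]oxolan-2-one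
Conditions: (R)-2-methyl-CBS-oxazaborolidine (0.3 equiv), BH3·SMe2, THF, −30 °C; then MeOH
Reagents that add atoms: none
Why: CBS reduction under catalyst control, with the alkenyl group as the large substituent, should give the (6R) allylic alcohol by 1,2-reduction, completing the 6,7-syn/7,8-syn triad.

Step 10
Reactants: 18 allylic alcohol
Product: 19 (4R,5S)-5-[2-(acetylsulfanyl)propyl]-4-[(1R,2E)-3-{[tert-butyl(dimethyl)silyl]oxymethyl}-6-chloro-1-[(triisopropylsilyl)oxy]hex-2-en-1-yl]oxolan-2-one
Conditions: TIPSOTf, 2,6-lutidine, CH2Cl2, −78 → 0 °C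
Reagents that add atoms: triisopropylsilyl trifluoromethanesulfonate, CC(C)[Si](C(C)C)(C(C)C)OS(=O)(=O)C(F)(F)F
Why: The bulky TIPS ether blocks O6 against translactonisation and against 1,3-silyl migration to O8 in the later basic steps.

Step 11
Reactants: 19 thioacetate chloride
Product: 21 eleven-membered sulfide (S bridging C1 and C10) fused to the γ-lactone, via thiol 20 (not isolated)
Conditions: pyrrolidine (1.2 equiv), degassed MeCN, 0 °C; then slow addition to Cs2CO3, NaI (cat.), DMF (1 mM), 45 °C
Reagents that add atoms: none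
Why: Chemoselective aminolysis of the thioacetate frees the thiol, whose caesium thiolate closes the eleven-membered thiacycle by intramolecular SN2 at the primary C1 halide under high dilution, a macrocyclic thioether alkylation.

Step 12
Reactants: 21 cyclic sulfide
Product: 22 eleven-membered cyclic sulfone
Conditions: (NH4)6Mo7O24·4H2O (10 mol %), 30% H2O2, EtOH, 0 °C → rt
Reagents that add atoms: hydrogen peroxide, OO
Why: Molybdate-catalysed peroxide oxidation takes the sulfide to the sulfone without epoxidising the trisubstituted alkene.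

Step 13
Reactants: 22 cyclic sulfone
Product: 27 (1(10)E)-15-(TBS-oxy)-6-(TIPS-oxy)germacra-1(10),4-dien-12,8-olide (11,13-dihydro; C3 and C6 cis on C4=C5), via carboxylate 23 (not isolated), via α-bromo sulfone 24 (not isolated), via thiirane dioxide 25 (not isolated), via diene carboxylate 26 (not isolated)
Conditions: KOH, t-BuOH, rt; then BrCF2CF2Br, KOH/Al2O3, t-BuOH/CH2Cl2, 0 °C → rt; then aq. KHSO4, PPTS (cat.), toluene, 40 °C
Reagents that add atoms: none
Why: Ramberg–Bäcklund reaction with in situ halogenation: KOH first opens the lactone to carboxylate 23, which removes the only competing acidic C–H (C11); the α-sulfonyl carbanion is then brominated at C1 (24), deprotonation at C10 closes the thiirane 1,1-dioxide 25 by 3-exo-tet displacement of bromide, and stereospecific loss of SO2 leaves the C1=C10 alkene in what is now the ten-membered carbocycle, after which acidification relactonises O8 onto C12. The closest known reaction type is the Ramberg–Bäcklund ring contraction of cyclic sulfones to cycloalkenes under KOH/Al2O3–polyhaloalkane conditions, which is known to reach strained medium rings. The ten-membered ring is closed as the C1–C10 bond of the episulfone (3-exo-tet), that is, by contraction of the eleven-membered thiacycle by its sulfur atom. No stereocentre is created: C10, an epimer mixture until now, becomes sp2, and C6, C7 and C8 are remote from the carbanions and should be untouched. The step needs E geometry at C1=C10 and halogenation only α to sulfur: the strongly basic medium should equilibrate the episulfone at C1 towards the isomer with C2 and C9 anti, neither α-carbon carries a β-leaving group (C2 and C9 are CH2), and the carboxylate, the silyl ethers and the C4=C5 alkene are inert to the bromine donor, which releases no carbene.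

Step 14
Reactants: 27 saturated lactone
Product: 30 (1(10)E)-15-(TBS-oxy)-6-(TIPS-oxy)germacra-1(10),4,11(13)-trien-12,8-olide, via Mannich base 28 (not isolated), via methiodide 29 (not isolated)
Conditions: LDA, THF, −78 °C; dimethyl(methylidene)ammonium iodide, −78 °C → rt; then MeI, MeOH, rt; then aq. NaHCO3, CH2Cl2
Reagents that add atoms: dimethyl(methylidene)ammonium iodide, C=[N+](C)C.[I-]
Why: Mannich reaction of the lactone enolate at C11, exhaustive N-methylation and β-elimination of trimethylamine install the exocyclic C11=C13 methylene without affecting any stereocentre.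

Step 15
Reactants: 30 bis-silyl ether
Product: 31 (6R,7S,8S,1(10)E)-6,15-dihydroxygermacra-1(10),4,11(13)-trien-12,8-olide
Conditions: HF·pyridine, THF, 0 °C → rt
Reagents that add atoms: none
Why: Fluoride-mediated cleavage of both silyl ethers under mildly acidic conditions, which the α-methylene lactone and the 1,5-diene should tolerate.

Step 16
Reactants: 13 (2E)-but-2-enal
Product: 32 (2Z)-2-iodobut-2-enal
Conditions: I2, K2CO3, DMAP (cat.), THF/H2O, rt
Reagents that add atoms: iodine, II
Why: Amine-catalysed α-iodination of the enal (conjugate addition, iodination, elimination) should give the thermodynamically preferred Z-isomer with iodine cis to the methyl group.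

Step 17
Reactants: 32 iodo enal
Product: 33 (2Z)-2-iodobut-2-en-1-ol
Conditions: NaBH4, CeCl3·7H2O, MeOH, 0 °C
Reagents that add atoms: none
Why: Luche 1,2-reduction of the enal leaves the vinyl iodide and its geometry intact.

Step 18
Reactants: 33 iodo alcohol
Product: 35 (2Z)-2-(hydroxymethyl)but-2-enoic acid, via dianion 34 (not isolated)
Conditions: NaH, THF, 0 °C; t-BuLi (2.1 equiv), −78 °C; CO2; then 1 M HCl
Reagents that add atoms: carbon dioxide, O=C=O
Why: Deprotonation of the hydroxyl and iodine–lithium exchange give a configurationally stable alkenyllithium that is carboxylated with retention, so CO2H ends cis to the methyl group.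

Step 19
Reactants: 35 hydroxy acid
Product: 36 (2Z)-2-(acetoxymethyl)but-2-enoic acid
Conditions: Ac2O, pyridine, CH2Cl2, 0 °C → rt; then H2O
Reagents that add atoms: acetic anhydride, CC(=O)OC(C)=O
Why: Acetylation of the primary alcohol, with any mixed anhydride of the acid hydrolysed on aqueous work-up.

Step 20
Reactants: 31 diol; 36 acetoxy acid
Product: 37 target, (6R,7S,8S)-15-{[(2Z)-2-(acetoxymethyl)but-2-enoyl]oxy}-6-hydroxygermacra-1(10)E,4,11(13)-trien-12,8-olide
Conditions: PPh3, DIAD, THF, 0 °C
Reagents that add atoms: none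
Why: Mitsunobu esterification should activate only the unhindered primary allylic C15 hydroxyl and leave the secondary C6 hydroxyl, and because the acid reacts as the nucleophile its Z-alkene and allylic acetate are not exposed to acyl activation or nucleophilic catalysts.

Compound list
1 | 4-chlorobutanoyl chloride | ClCCCC(Cl)=O | starting material
2 | 2,2-dimethyl-1,3-dioxane-4,6-dione | CC1(C)OC(=O)CC(=O)O1 | starting material
3 | 5-(4-chlorobutanoyl)-2,2-dimethyl-1,3-dioxane-4,6-dione | CC1(C)OC(=O)C(C(=O)CCCCl)C(=O)O1 | intermediate (not isolated)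
4 | methyl 6-chloro-3-oxohexanoate | COC(=O)CC(=O)CCCCl | intermediate
5 | methyl (2E)-6-chloro-3-[(trifluoromethylsulfonyl)oxy]hex-2-enoate (triflate trans to ester) | COC(=O)/C=C(/OS(=O)(=O)C(F)(F)F)CCCCl | intermediate
6 | (tributylstannyl)methanol | CCCC[Sn](CCCC)(CCCC)CO | starting material
7 | methyl (2E)-6-chloro-3-(hydroxymethyl)hex-2-enoate (CH2OH trans to ester) | COC(=O)/C=C(/CO)CCCCl | intermediate
8 | methyl (2E)-3-{[tert-butyl(dimethyl)silyl]oxymethyl}-6-chlorohex-2-enoate | COC(=O)/C=C(/CO[Si](C)(C)C(C)(C)C)CCCCl | intermediate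
9 | (2E)-3-{[tert-butyl(dimethyl)silyl]oxymethyl}-6-chlorohex-2-enoic acid | OC(=O)/C=C(/CO[Si](C)(C)C(C)(C)C)CCCCl | intermediate
10 | (3-ethoxy-3-oxopropyl)zinc bromide | CCOC(=O)CC[Zn]Br | starting material
11 | (2E)-3-{[tert-butyl(dimethyl)silyl]oxymethyl}-6-chlorohex-2-enoyl chloride | ClC(=O)/C=C(/CO[Si](C)(C)C(C)(C)C)CCCCl | intermediate (not isolated)
12 | ethyl (5E)-6-{[tert-butyl(dimethyl)silyl]oxymethyl}-9-chloro-4-oxonon-5-enoate (ketone cis to the chloropropyl chain) | CCOC(=O)CCC(=O)/C=C(/CO[Si](C)(C)C(C)(C)C)CCCCl | intermediate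
13 | (2E)-but-2-enal | C/C=C/C=O | starting material
14 | ethanethioic S-acid | CC(=O)S | starting material
15 | S-(4-oxobutan-2-yl) ethanethioate, racemic | CC(CC=O)SC(C)=O | intermediate
16 | ethyl (3R,5E)-3-[(1S)-3-(acetylsulfanyl)-1-hydroxybutyl]-6-{[tert-butyl(dimethyl)silyl]oxymethyl}-9-chloro-4-oxonon-5-enoate (7,8-syn aldol) | CCOC(=O)C[C@@H](C(=O)/C=C(/CO[Si](C)(C)C(C)(C)C)CCCCl)[C@@H](O)CC(C)SC(C)=O | intermediate (not isolated)
17 | (4R,5S)-5-[2-(acetylsulfanyl)propyl]-4-[(2E)-3-{[tert-butyl(dimethyl)silyl]oxymethyl}-6-chlorohex-2-enoyl]oxolan-2-one (trans lactone) | O=C1C[C@@H](C(=O)/C=C(/CO[Si](C)(C)C(C)(C)C)CCCCl)[C@H](CC(C)SC(C)=O)O1 | intermediate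
18 | (4S,5S)-5-[2-(acetylsulfanyl)propyl]-4-[(1R,2E)-3-{[tert-butyl(dimethyl)silyl]oxymethyl}-6-chloro-1-hydroxyhex-2-en-1-yl]oxolan-2-one | O=C1C[C@@H]([C@H](O)/C=C(/CO[Si](C)(C)C(C)(C)C)CCCCl)[C@H](CC(C)SC(C)=O)O1 | intermediate
19 | (4R,5S)-5-[2-(acetylsulfanyl)propyl]-4-[(1R,2E)-3-{[tert-butyl(dimethyl)silyl]oxymethyl}-6-chloro-1-[(triisopropylsilyl)oxy]hex-2-en-1-yl]oxolan-2-one | O=C1C[C@@H]([C@H](O[Si](C(C)C)(C(C)C)C(C)C)/C=C(/CO[Si](C)(C)C(C)(C)C)CCCCl)[C@H](CC(C)SC(C)=O)O1 | intermediate
20 | free thiol of 19 (2-sulfanylpropyl side chain) | O=C1C[C@@H]([C@H](O[Si](C(C)C)(C(C)C)C(C)C)/C=C(/CO[Si](C)(C)C(C)(C)C)CCCCl)[C@H](CC(C)S)O1 | intermediate (not isolated)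
21 | eleven-membered sulfide: S bridges C1 and C10; γ-lactone (C12/O8) trans-fused at C7/C8; C4=C5 with C3 and C6 cis; 6-OTIPS (6R), 15-OTBS, 8S | O=C1C[C@@H]2[C@@H](O1)CC(C)SCCC/C(CO[Si](C)(C)C(C)(C)C)=C\[C@H]2O[Si](C(C)C)(C(C)C)C(C)C | intermediate
22 | eleven-membered sulfone (S,S-dioxide of 21) | O=C1C[C@@H]2[C@@H](O1)CC(C)S(=O)(=O)CCC/C(CO[Si](C)(C)C(C)(C)C)=C\[C@H]2O[Si](C(C)C)(C(C)C)C(C)C | intermediate
23 | potassium salt of the seco acid of 22 (8-hydroxy, C12 carboxylate) | [K+].[O-]C(=O)C[C@@H]1[C@@H](O)CC(C)S(=O)(=O)CCC/C(CO[Si](C)(C)C(C)(C)C)=C\[C@H]1O[Si](C(C)C)(C(C)C)C(C)C | intermediate (not isolated)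
24 | 1-bromo derivative of 23 (α-bromo sulfone) | [K+].[O-]C(=O)C[C@@H]1[C@@H](O)CC(C)S(=O)(=O)C(Br)CC/C(CO[Si](C)(C)C(C)(C)C)=C\[C@H]1O[Si](C(C)C)(C(C)C)C(C)C | intermediate (not isolated)
25 | thiirane 1,1-dioxide spanning C1 and C10 on the ten-membered ring (C2 and C9 anti) | [K+].[O-]C(=O)C[C@@H]1[C@@H](O)CC2(C)C(CC/C(CO[Si](C)(C)C(C)(C)C)=C\[C@H]1O[Si](C(C)C)(C(C)C)C(C)C)S2(=O)=O | intermediate (not isolated)
26 | potassium salt of the ring-contracted hydroxy acid (1(10)E-alkene) | [K+].[O-]C(=O)C[C@@H]1[C@@H](O)C/C(C)=C/CC/C(CO[Si](C)(C)C(C)(C)C)=C\[C@H]1O[Si](C(C)C)(C(C)C)C(C)C | intermediate (not isolated)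
27 | (1(10)E)-15-(TBS-oxy)-6-(TIPS-oxy)germacra-1(10),4-dien-12,8-olide (11,13-dihydro; C3/C6 cis on C4=C5; 6R, 8S) | O=C1C[C@@H]2[C@@H](O1)C/C(C)=C/CC/C(CO[Si](C)(C)C(C)(C)C)=C\[C@H]2O[Si](C(C)C)(C(C)C)C(C)C | intermediate
28 | 11-(dimethylaminomethyl) derivative of 27 | CN(C)CC1[C@@H]2[C@@H](OC1=O)C/C(C)=C/CC/C(CO[Si](C)(C)C(C)(C)C)=C\[C@H]2O[Si](C(C)C)(C(C)C)C(C)C | intermediate (not isolated)
29 | trimethylammonium iodide of 28 | C[N+](C)(C)CC1[C@@H]2[C@@H](OC1=O)C/C(C)=C/CC/C(CO[Si](C)(C)C(C)(C)C)=C\[C@H]2O[Si](C(C)C)(C(C)C)C(C)C.[I-] | intermediate (not isolated)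
30 | (1(10)E)-15-(TBS-oxy)-6-(TIPS-oxy)germacra-1(10),4,11(13)-trien-12,8-olide | C=C1[C@@H]2[C@@H](OC1=O)C/C(C)=C/CC/C(CO[Si](C)(C)C(C)(C)C)=C\[C@H]2O[Si](C(C)C)(C(C)C)C(C)C | intermediate
31 | (6R,7S,8S,1(10)E)-6,15-dihydroxygermacra-1(10),4,11(13)-trien-12,8-olide | C=C1[C@@H]2[C@@H](OC1=O)C/C(C)=C/CC/C(CO)=C\[C@H]2O | intermediate
32 | (2Z)-2-iodobut-2-enal | C/C=C(\I)C=O | intermediate
33 | (2Z)-2-iodobut-2-en-1-ol | C/C=C(\I)CO | intermediate
34 | sodium (2E)-2-lithiobut-2-en-1-olate | C/C=C(\[Li])C[O-].[Na+] | intermediate (not isolated)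
35 | (2Z)-2-(hydroxymethyl)but-2-enoic acid | C/C=C(\C(=O)O)CO | intermediate
36 | (2Z)-2-(acetoxymethyl)but-2-enoic acid | C/C=C(\C(=O)O)COC(C)=O | intermediate
37 | (6R,7S,8S)-15-{[(2Z)-2-(acetoxymethyl)but-2-enoyl]oxy}-6-hydroxygermacra-1(10)E,4,11(13)-trien-12,8-olide | C=C1C(=O)O[C@H]2C/C(C)=C/CC/C(COC(=O)/C(=C\C)COC(C)=O)=C\[C@@H](O)[C@H]12 | target

Total step count: 20. Longest linear sequence: 15 steps (steps 1–6, 8–15 and 20).

Steps most likely to fail

Step 13 (ring contraction). What may go wrong: the cis-fused thiirane dioxide may collapse before it epimerises and give the ring-cis (Z) C1=C10 isomer; halogen transfer to the hindered sulfone carbanion on the solid base may be incomplete; the C8 alkoxide may react with the bromine donor or the hydroxy acid may relactonise poorly. Fallback, a stepwise Ramberg–Bäcklund reaction on the intact lactone in an aprotic medium: it sets out from sulfide 21. N-Chlorosuccinimide (CCl4, 0 °C) should chlorinate the sulfide next to sulfur to give the α-chloro sulfide F1 (a C10 regioisomer would converge). mCPBA (2.2 equiv, NaHCO3, CH2Cl2, −10 °C) should then give the α-chloro sulfone F2, and KOtBu (3 equiv, THF, −78 → 0 °C; one equivalent is consumed by the lactone enolate) should close the thiirane dioxide F3 (not isolated), which loses SO2. Strong alkoxide base in an aprotic solvent is the variant known to favour E-alkenes. The fallback comes back to the route at compound 27.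

Step 11 (macrocyclic thioether alkylation). What may go wrong: intermolecular S-alkylation to oligomers, oxidative disulfide formation from the free thiol, or opening of the lactone by amine or thiolate. Fallback, ring closure at the sulfone oxidation level by sulfinate alkylation: it sets out from 19. After S-deacetylation (pyrrolidine), the thiol is trapped by conjugate addition to methyl acrylate (Et3N) to give the sulfide ester F4, which is oxidised ((NH4)6Mo7O24·4H2O, H2O2, EtOH) to the sulfone ester F5. Cs2CO3 with NaI (cat.) in DMF at high dilution and 60 °C should release the caesium sulfinate F6 (not isolated) by retro-Michael loss of methyl acrylate; the sulfinate, which cannot dimerise oxidatively and does not attack the lactone, S-alkylates the C1 halide. The fallback comes back to the route at sulfone 22, so step 12 is skipped.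

Step 8 (enantioselective boron aldol). What may go wrong: insufficient enantiofacial discrimination by the boron ligands, or competing enolisation towards the γ-positions of the enone. Fallback, a racemic aldol followed by separation of diastereomers after the reagent-controlled reduction: it sets out from 12 and 15. Bu2BOTf/i-Pr2NEt (CH2Cl2, −78 °C) and the same acid lactonisation should give the syn aldol as the racemate, that is 16 together with its enantiomer F7 (not isolated), and then 17 together with its enantiomer F8. The (R)-CBS reduction of step 9, applied to this racemate, should convert 17 into 18 and F8 into the (6R,7R,8R)-diastereomer F9, which differs from 18 in relative configuration and is removed by chromatography. The fallback comes back to the route at compound 18.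

Further compounds
F1 | step 13 | 1-chloro derivative of sulfide 21 (α-chloro sulfide) | O=C1C[C@@H]2[C@@H](O1)CC(C)SC(Cl)CC/C(CO[Si](C)(C)C(C)(C)C)=C\[C@H]2O[Si](C(C)C)(C(C)C)C(C)C
F2 | step 13 | 1-chloro derivative of sulfone 22 (α-chloro sulfone) | O=C1C[C@@H]2[C@@H](O1)CC(C)S(=O)(=O)C(Cl)CC/C(CO[Si](C)(C)C(C)(C)C)=C\[C@H]2O[Si](C(C)C)(C(C)C)C(C)C
F3 | step 13 | thiirane 1,1-dioxide spanning C1 and C10, lactone closed | O=C1C[C@@H]2[C@@H](O1)CC3(C)C(CC/C(CO[Si](C)(C)C(C)(C)C)=C\[C@H]2O[Si](C(C)C)(C(C)C)C(C)C)S3(=O)=O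
F4 | step 11 | methyl 3-sulfanylpropanoate thioether of thiol 20 (sulfide ester) | O=C1C[C@@H]([C@H](O[Si](C(C)C)(C(C)C)C(C)C)/C=C(/CO[Si](C)(C)C(C)(C)C)CCCCl)[C@H](CC(C)SCCC(=O)OC)O1
F5 | step 11 | sulfone of F4 (β-sulfonyl ester) | O=C1C[C@@H]([C@H](O[Si](C(C)C)(C(C)C)C(C)C)/C=C(/CO[Si](C)(C)C(C)(C)C)CCCCl)[C@H](CC(C)S(=O)(=O)CCC(=O)OC)O1
F6 | step 11 | caesium sulfinate at C10 of the open-chain chloride | O=C1C[C@@H]([C@H](O[Si](C(C)C)(C(C)C)C(C)C)/C=C(/CO[Si](C)(C)C(C)(C)C)CCCCl)[C@H](CC(C)S(=O)[O-])O1.[Cs+]
F7 | step 8 | enantiomer of aldol hydroxy ester 16 | CCOC(=O)C[C@H](C(=O)/C=C(/CO[Si](C)(C)C(C)(C)C)CCCCl)[C@H](O)CC(C)SC(C)=O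
F8 | step 8 | enantiomer of lactone ketone 17, (4S,5R) | O=C1C[C@H](C(=O)/C=C(/CO[Si](C)(C)C(C)(C)C)CCCCl)[C@@H](CC(C)SC(C)=O)O1
F9 | step 8 | (6R,7R,8R)-diastereomer of alcohol 18 | O=C1C[C@H]([C@H](O)/C=C(/CO[Si](C)(C)C(C)(C)C)CCCCl)[C@@H](CC(C)SC(C)=O)O1
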